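The route rests on making the only endocyclic double bond of the ten-membered carbocycle, the Z-trisubstituted alkene CH=C(CH3) (C1=C10) beside the carbinol C2, by extrusion of a ring atom. An eleven-membered thiacycle 1,1-dioxide, in which sulfur bridges C1 and C10, undergoes a Ramberg–Bäcklund ring contraction: one operation forges the C1–C10 bond, expels SO2 and leaves the carbocycle with the Z alkene. The thiacycle is closed by soft S-alkylation of a seco-thiol whose C5–C8 stereotetrad comes from (R)-glyceraldehyde, a Felkin-controlled Nozaki–Hiyama–Kishi coupling and an indium Barbier reaction that also brings in the masked α-methylene lactone. Acylations and an oxidative lactonisation finish the synthesis.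

Key step: step 16

Remark (atom labels): ring carbons are C1 (=CH), C2 (CHOH), C3 (CH2), C4 (C=C15H2), C5 (CHOAc), C6 (CH–O of the lactone), C7 (CH–C11), C8 (CHO-tigloyl), C9 (CH2), C10 (=C–C14H3); C11(=C13H2)–C12(=O) complete the lactone; in these labels the target is 2R,5S,6R,7R,8R,1(10)Z.

Remark (assumption): aldehyde 18 is used as the racemate, so the sulfur-bearing carbon C10 is an inconsequential pair of epimers in 19–25 (written without a descriptor) until it becomes sp2 in step 16; the carbinol carbon of 14 is likewise an epimer pair that is erased in step 9.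

Step 1
Reactants: 1 (R)-epichlorohydrin; 2 (1-bromovinyl)trimethylsilane
Product: 4 (R)-1-chloro-4-(trimethylsilyl)pent-4-en-2-ol, via Grignard reagent 3 (not isolated)
Conditions: 2, Mg, THF; then CuI (10 mol%), 1, −30 → 0 °C
Reagents that add atoms: none
Why: Copper-catalysed Grignard opening of the epoxide at its unsubstituted carbon (SN2) attaches the C4(Si)=C15 unit to C3, while the C2 stereocentre and the chloride of (R)-epichlorohydrin stay untouched.

Step 2
Reactants: 4 (R)-1-chloro-4-(trimethylsilyl)pent-4-en-2-ol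
Product: 5 TBS ether of 4
Conditions: TBSCl, imidazole, DMF, rt
Reagents that add atoms: tert-butyldimethylsilyl chloride, CC(C)(C)[Si](C)(C)Cl
Why: Silylation of the secondary alcohol (Corey conditions) masks C2–OH with a group that should survive every later step up to the final desilylation.

Step 3
Reactants: 5 TBS ether of 4
Product: 6 (R)-tert-butyl[(1-chloro-4-iodopent-4-en-2-yl)oxy]dimethylsilane
Conditions: NIS, HFIP, 0 °C
Reagents that add atoms: N-iodosuccinimide, O=C1CCC(=O)N1I
Why: Electrophilic ipso-iododesilylation of the vinylsilane exchanges C–Si for C–I and gives the 2-iodoalkene needed for the Ni/Cr coupling.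

Step 4
Reactants: 6 vinyl iodide; 7 (R)-2,2-dimethyl-1,3-dioxolane-4-carbaldehyde
Product: 8 (1S,4R)-4-[(tert-butyldimethylsilyl)oxy]-5-chloro-1-[(4R)-2,2-dimethyl-1,3-dioxolan-4-yl]-2-methylidenepentan-1-ol
Conditions: CrCl2, NiCl2 (cat.), DMSO, rt
Reagents that add atoms: none
Why: Nozaki–Hiyama–Kishi coupling in which the alkenylchromium(III) species adds to the α-alkoxy aldehyde under Felkin–Anh control (attack anti to the dioxolane C–O bond), which should set C5 anti to the C6 oxygen inherited from (R)-glyceraldehyde; the minor C5 epimer would be removed by chromatography.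

Step 5
Reactants: 8 NHK adduct
Product: 9 (2R,3S,6R)-6-[(tert-butyldimethylsilyl)oxy]-7-chloro-4-methylideneheptane-1,2,3-triol
Conditions: AcOH–H2O (4:1), rt
Reagents that add atoms: none
Why: Acid-catalysed acetal hydrolysis frees the terminal diol, and a secondary TBS ether is stable to aqueous acetic acid at room temperature.

Step 6
Reactants: 9 triol
Product: 10 tris(triethylsilyl) ether of 9
Conditions: TESCl, imidazole, DMAP (cat.), DMF, rt
Reagents that add atoms: chlorotriethylsilane, CC[Si](CC)(CC)Cl
Why: Exhaustive silylation, with triethylsilyl chosen because the primary ether can be oxidised directly in step 7 and the secondary ones can later be removed beside the TBS ether.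

Step 7
Reactants: 10 tris(triethylsilyl) ether
Product: 11 (2S,3S,6R)-6-[(tert-butyldimethylsilyl)oxy]-7-chloro-4-methylidene-2,3-bis[(triethylsilyl)oxy]heptanal
Conditions: (COCl)2, DMSO, CH2Cl2, −78 → −30 °C; then Et3N
Reagents that add atoms: none
Why: Under Swern conditions the primary triethylsilyl ether is cleaved and oxidised selectively (secondary silyl ethers are inert), which should give the α-silyloxy aldehyde without epimerisation.

Step 8
Reactants: 11 aldehyde; 12 methyl propiolate
Product: 14 methyl (4R,5S,8R)-8-[(tert-butyldimethylsilyl)oxy]-9-chloro-3-hydroxy-2,6-dimethylidene-4,5-bis[(triethylsilyl)oxy]nonanoate (C3 epimers), via vinylalane 13 (not isolated)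
Conditions: DIBAL-H, NMO, THF, 0 °C, 12; then 11, 0 °C → rt
Reagents that add atoms: none
Why: Vinylalumination (a Morita–Baylis–Hillman equivalent), in which 1,4-hydroalumination of methyl propiolate gives vinylalane 13 that adds to the aldehyde under non-basic conditions; the new carbinol centre is erased in step 9.

Step 9
Reactants: 14 Baylis–Hillman-type adduct
Product: 15 methyl (2Z,4R,5S,8R)-2-(bromomethyl)-8-[(tert-butyldimethylsilyl)oxy]-9-chloro-6-methylidene-4,5-bis[(triethylsilyl)oxy]non-2-enoate
Conditions: CBr4, PPh3, CH2Cl2, 0 °C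
Reagents that add atoms: tetrabromomethane, BrC(Br)(Br)Br
Why: Appel bromination of the Baylis–Hillman-type alcohol should proceed with allylic transposition (SN2′) to the conjugated, thermodynamically preferred (Z)-2-(bromomethyl)enoate.

Step 10
Reactants: 16 crotonaldehyde; 17 thioacetic acid
Product: 18 3-(acetylsulfanyl)butanal (racemic)
Conditions: Et3N (cat.), CH2Cl2, 0 °C → rt
Reagents that add atoms: none
Why: Thia-Michael addition of the thioacid to the enal gives the β-acetylthio aldehyde, whose stereocentre (C10) is racemic by design because it is destroyed in step 16.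

Step 11
Reactants: 15 allylic bromide; 18 3-(acetylsulfanyl)butanal
Product: 19 C7/C8-syn hydroxy ester (C1–Cl, C10–SAc)
Conditions: In powder, THF–H2O (3:1), rt
Reagents that add atoms: none
Why: Indium-mediated Barbier allylation in which the γ-substituted 2-(methoxycarbonyl)allylindium reacts at its γ-carbon through a chair transition state to give the syn (C7/C8) adduct, and the aldehyde approaches C7 anti to the C5 chain with H6 eclipsing the allyl unit (A1,3 strain), so that C6 should control C7 and, through the syn preference, C8.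

Step 12
Reactants: 19 hydroxy ester
Product: 20 mercapto diol (C8–OH, C12–OH, C10–SH, C1–Cl)
Conditions: DIBAL-H (excess), CH2Cl2, −78 → 0 °C; Rochelle salt
Reagents that add atoms: none
Why: DIBAL-H reduces the enoate 1,2 to the allylic alcohol and cleaves the thioacetate to the thiol in one operation, which removes the Michael acceptor before any thiolate is generated.

Step 13
Reactants: 20 mercapto diol
Product: 21 eleven-membered thiacycle (sulfide; C8–OH, C12–OH)
Conditions: Cs2CO3, NaI (cat.), degassed DMF (1 mM, slow addition), 60 °C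
Reagents that add atoms: none
Why: Intramolecular thiolate S-alkylation (SN2 at the primary chloride with iodide catalysis and the caesium effect, high dilution) closes the eleven-membered thiacycle without touching a stereocentre.

Step 14
Reactants: 21 thiacycle diol
Product: 22 C12-O-triethylsilyl thiacycle (C8–OH free)
Conditions: TESCl, imidazole, CH2Cl2, −40 °C
Reagents that add atoms: chlorotriethylsilane, CC[Si](CC)(CC)Cl
Why: Chemoselective silylation of the primary allylic alcohol over the hindered secondary C8 hydroxyl, which is kept free for the later tigloylation.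

Step 15
Reactants: 22 sulfide
Product: 23 thiacycle 1,1-dioxide (sulfone)
Conditions: (NH4)6Mo7O24·4H2O (cat.), 30% H2O2, EtOH, 0 °C → rt
Reagents that add atoms: hydrogen peroxide, OO
Why: Molybdate-catalysed hydrogen peroxide oxidation converts the sulfide to the sulfone chemoselectively in the presence of alkenes and silyl ethers.

Step 16
Reactants: 23 thiacycle 1,1-dioxide
Product: 26 (Z)-cyclodecenol (C1=C10, C8–OH free), via α-bromo sulfone 24 (not isolated), via episulfone 25 (not isolated)
Conditions: CBr2F2, KOH/Al2O3, t-BuOH–CH2Cl2, 0 °C → rt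
Reagents that add atoms: none
Why: Reversible deprotonation α to the sulfone and bromine transfer from CBr2F2 give α-bromo sulfone 24; deprotonation at the other α-carbon (C10) and intramolecular displacement of bromide form the C1–C10 bond as thiirane 1,1-dioxide 25, which loses SO2 stereospecifically to give the alkene. The closest known reaction type is the Ramberg–Bäcklund reaction in its one-pot halogenative (Chan) form, applied as a ring contraction of a cyclic sulfone. The only ring closed is the three-membered episulfone (3-exo-tet, transannular in the eleven-membered ring); its cheletropic collapse turns the eleven-membered thiacycle into the ten-membered carbocycle with one ring atom fewer. No stereocentre is formed and the stereogenic C10 is erased, so both epimers of 23 converge. The step needs Z geometry and must outrun E1cB loss of the C2 silyloxide: the ring should hold the two chain arms cis on the episulfone (the cis-fused bicycle and the Z-cyclodecene are the less strained) and the extrusion is stereospecific, while capture of the C1 carbanion by excess CBr2F2 at 0 °C should be faster than expulsion of the poor silyloxide leaving group, in line with the known tolerance of β-alkoxy sulfones to these conditions.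

Step 17
Reactants: 26 (Z)-cyclodecenol
Product: 27 C8 tiglate
Conditions: tigloyl chloride, pyridine, DMAP, CH2Cl2, 0 °C → rt
Reagents that add atoms: (E)-2-methylbut-2-enoyl chloride, C/C=C(\C)C(=O)Cl
Why: DMAP-catalysed acylation of the only free hydroxyl (C8) with the E-configured acid chloride should install the tiglate without double-bond isomerisation.

Step 18
Reactants: 27 C8 tiglate
Product: 28 triol (C5–OH, C6–OH, C12–OH; C2–OTBS)
Conditions: PPTS, MeOH, 0 °C → rt
Reagents that add atoms: none
Why: Acid-catalysed methanolysis removes the three triethylsilyl ethers and leaves the more robust secondary TBS ether and the tiglate.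

Step 19
Reactants: 28 triol
Product: 31 α-methylene-γ-butyrolactone (C5–OH free), via enal 29 (not isolated), via lactol 30 (not isolated)
Conditions: [Cu(MeCN)4]OTf, 2,2′-bipyridine, TEMPO, N-methylimidazole (all cat.), air, MeCN, rt
Reagents that add atoms: none
Why: Copper/TEMPO aerobic oxidation is selective for the primary allylic alcohol; enal 29 should be trapped by the cis-disposed C6 hydroxyl as the five-membered lactol 30 (5-exo-trig, favoured over six-ring closure by O5), which is oxidised on to the lactone without glycol cleavage.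

Step 20
Reactants: 31 hydroxy lactone
Product: 32 C5 acetate
Conditions: Ac2O, pyridine, DMAP (cat.), CH2Cl2, 0 °C
Reagents that add atoms: acetic anhydride, CC(=O)OC(C)=O
Why: Acetylation of the one remaining hydroxyl (C5) under standard nucleophilic catalysis.

Step 21
Reactants: 32 silyl-protected target
Product: 33 CNP0210609.1 (target)
Conditions: HF·pyridine, pyridine, THF, 0 °C → rt
Reagents that add atoms: none
Why: Fluoride-mediated cleavage of the TBS ether under buffered, mildly acidic conditions should leave both esters and the α-methylene lactone intact and free the C2 hydroxyl.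

Compound list

1 | (R)-epichlorohydrin | ClC[C@H]1CO1 | starting material
2 | (1-bromovinyl)trimethylsilane | C=C(Br)[Si](C)(C)C | starting material
3 | [1-(trimethylsilyl)vinyl]magnesium bromide | C=C([Mg]Br)[Si](C)(C)C | intermediate (not isolated)
4 | (R)-1-chloro-4-(trimethylsilyl)pent-4-en-2-ol | ClC[C@H](O)CC(=C)[Si](C)(C)C | intermediate
5 | (R)-tert-butyl{[1-chloro-4-(trimethylsilyl)pent-4-en-2-yl]oxy}dimethylsilane | ClC[C@H](O[Si](C)(C)C(C)(C)C)CC(=C)[Si](C)(C)C | intermediate
6 | (R)-tert-butyl[(1-chloro-4-iodopent-4-en-2-yl)oxy]dimethylsilane | ClC[C@H](O[Si](C)(C)C(C)(C)C)CC(=C)I | intermediate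
7 | (R)-2,2-dimethyl-1,3-dioxolane-4-carbaldehyde | O=C[C@@H]1OC(C)(C)OC1 | starting material
8 | (1S,4R)-4-[(tert-butyldimethylsilyl)oxy]-5-chloro-1-[(4R)-2,2-dimethyl-1,3-dioxolan-4-yl]-2-methylidenepentan-1-ol | ClC[C@H](O[Si](C)(C)C(C)(C)C)CC(=C)[C@H](O)[C@@H]1OC(C)(C)OC1 | intermediate
9 | (2R,3S,6R)-6-[(tert-butyldimethylsilyl)oxy]-7-chloro-4-methylideneheptane-1,2,3-triol | ClC[C@H](O[Si](C)(C)C(C)(C)C)CC(=C)[C@H](O)[C@H](O)CO | intermediate
10 | (2R,3S,6R)-1,2,3-tris-O-(triethylsilyl) ether of 9 | ClC[C@H](O[Si](C)(C)C(C)(C)C)CC(=C)[C@H](O[Si](CC)(CC)CC)[C@H](O[Si](CC)(CC)CC)CO[Si](CC)(CC)CC | intermediate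
11 | (2S,3S,6R)-6-[(tert-butyldimethylsilyl)oxy]-7-chloro-4-methylidene-2,3-bis[(triethylsilyl)oxy]heptanal | ClC[C@H](O[Si](C)(C)C(C)(C)C)CC(=C)[C@H](O[Si](CC)(CC)CC)[C@H](O[Si](CC)(CC)CC)C=O | intermediate
12 | methyl propiolate | C#CC(=O)OC | starting material
13 | methyl 2-(diisobutylalumanyl)acrylate (vinylalane) | C=C(C(=O)OC)[Al](CC(C)C)CC(C)C | intermediate (not isolated)
14 | methyl (4R,5S,8R)-8-[(tert-butyldimethylsilyl)oxy]-9-chloro-3-hydroxy-2,6-dimethylidene-4,5-bis[(triethylsilyl)oxy]nonanoate, C3 epimers | ClC[C@H](O[Si](C)(C)C(C)(C)C)CC(=C)[C@H](O[Si](CC)(CC)CC)[C@H](O[Si](CC)(CC)CC)C(O)C(=C)C(=O)OC | intermediate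
15 | methyl (2Z,4R,5S,8R)-2-(bromomethyl)-8-[(tert-butyldimethylsilyl)oxy]-9-chloro-6-methylidene-4,5-bis[(triethylsilyl)oxy]non-2-enoate | ClC[C@H](O[Si](C)(C)C(C)(C)C)CC(=C)[C@H](O[Si](CC)(CC)CC)[C@H](O[Si](CC)(CC)CC)/C=C(\CBr)C(=O)OC | intermediate
16 | (E)-crotonaldehyde | C/C=C/C=O | starting material
17 | thioacetic acid | CC(=O)S | starting material
18 | 3-(acetylsulfanyl)butanal, racemic | CC(=O)SC(C)CC=O | intermediate
19 | seco hydroxy ester: ClCH2(C1)–CH(OTBS)(C2)–CH2–C(=CH2)(C4)–CH(OTES)(C5)–CH(OTES)(C6)–CH[C(=CH2)CO2Me](C7)–CH(OH)(C8)–CH2–CH(CH3)SAc(C10); C2, C5, C6, C7, C8 arranged as in the target, C10 epimers | ClC[C@H](O[Si](C)(C)C(C)(C)C)CC(=C)[C@H](O[Si](CC)(CC)CC)[C@H](O[Si](CC)(CC)CC)[C@H](C(=C)C(=O)OC)[C@H](O)CC(C)SC(C)=O | intermediate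
20 | seco mercapto diol: as 19 with C11(=CH2)–CH2OH and C10–SH | ClC[C@H](O[Si](C)(C)C(C)(C)C)CC(=C)[C@H](O[Si](CC)(CC)CC)[C@H](O[Si](CC)(CC)CC)[C@H](C(=C)CO)[C@H](O)CC(C)S | intermediate
21 | eleven-membered thiacycle (S bridges C1 and C10): C2–OTBS, C4=CH2, C5–OTES, C6–OTES, C7–C(=CH2)CH2OH, C8–OH, C10–CH3 (epimers) | C1[C@H](O[Si](C)(C)C(C)(C)C)CC(=C)[C@H](O[Si](CC)(CC)CC)[C@H](O[Si](CC)(CC)CC)[C@H](C(=C)CO)[C@H](O)CC(C)S1 | intermediate
22 | thiacycle 21 with C12–OTES | C1[C@H](O[Si](C)(C)C(C)(C)C)CC(=C)[C@H](O[Si](CC)(CC)CC)[C@H](O[Si](CC)(CC)CC)[C@H](C(=C)CO[Si](CC)(CC)CC)[C@H](O)CC(C)S1 | intermediate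
23 | 1,1-dioxide (sulfone) of 22 | C1[C@H](O[Si](C)(C)C(C)(C)C)CC(=C)[C@H](O[Si](CC)(CC)CC)[C@H](O[Si](CC)(CC)CC)[C@H](C(=C)CO[Si](CC)(CC)CC)[C@H](O)CC(C)S1(=O)=O | intermediate
24 | C1-bromo derivative of sulfone 23 (C1 and C10 epimers) | BrC1[C@H](O[Si](C)(C)C(C)(C)C)CC(=C)[C@H](O[Si](CC)(CC)CC)[C@H](O[Si](CC)(CC)CC)[C@H](C(=C)CO[Si](CC)(CC)CC)[C@H](O)CC(C)S1(=O)=O | intermediate (not isolated)
25 | cis-fused thiirane 1,1-dioxide spanning C1 and C10 (bicyclo[8.1.0]; fusion face not specified) | C12[C@H](O[Si](C)(C)C(C)(C)C)CC(=C)[C@H](O[Si](CC)(CC)CC)[C@H](O[Si](CC)(CC)CC)[C@H](C(=C)CO[Si](CC)(CC)CC)[C@H](O)CC1(C)S2(=O)=O | intermediate (not isolated)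
26 | (Z)-cyclodecenol: C1=C10 (Z), C2–OTBS, C4=CH2, C5–OTES, C6–OTES, C7–C(=CH2)CH2OTES, C8–OH | C/C1=C/[C@H](O[Si](C)(C)C(C)(C)C)CC(=C)[C@H](O[Si](CC)(CC)CC)[C@H](O[Si](CC)(CC)CC)[C@H](C(=C)CO[Si](CC)(CC)CC)[C@H](O)C1 | intermediate
27 | C8 tiglate of 26 | C/C1=C/[C@H](O[Si](C)(C)C(C)(C)C)CC(=C)[C@H](O[Si](CC)(CC)CC)[C@H](O[Si](CC)(CC)CC)[C@H](C(=C)CO[Si](CC)(CC)CC)[C@H](OC(=O)/C(C)=C/C)C1 | intermediate
28 | triol: C5–OH, C6–OH, C12–OH; C2–OTBS, C8–O-tigloyl | C/C1=C/[C@H](O[Si](C)(C)C(C)(C)C)CC(=C)[C@H](O)[C@H](O)[C@H](C(=C)CO)[C@H](OC(=O)/C(C)=C/C)C1 | intermediate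
29 | enal: 28 with C12 as CHO | C/C1=C/[C@H](O[Si](C)(C)C(C)(C)C)CC(=C)[C@H](O)[C@H](O)[C@H](C(=C)C=O)[C@H](OC(=O)/C(C)=C/C)C1 | intermediate (not isolated)
30 | cis-fused α-methylene lactol (C6–O–C12; anomers) | C/C1=C/[C@H](O[Si](C)(C)C(C)(C)C)CC(=C)[C@H](O)[C@@H]2OC(O)C(=C)[C@@H]2[C@H](OC(=O)/C(C)=C/C)C1 | intermediate (not isolated)
31 | cis-fused α-methylene-γ-butyrolactone with C5–OH, C2–OTBS, C8–O-tigloyl | C/C1=C/[C@H](O[Si](C)(C)C(C)(C)C)CC(=C)[C@H](O)[C@@H]2OC(=O)C(=C)[C@@H]2[C@H](OC(=O)/C(C)=C/C)C1 | intermediate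
32 | C5 acetate of 31 (C2-O-TBS ether of the target) | C/C1=C/[C@H](O[Si](C)(C)C(C)(C)C)CC(=C)[C@H](OC(C)=O)[C@@H]2OC(=O)C(=C)[C@@H]2[C@H](OC(=O)/C(C)=C/C)C1 | intermediate
33 | CNP0210609.1 (2R,5S,6R,7R,8R,1(10)Z in the labels above) | C=C1C(=O)O[C@@H]2[C@H]1[C@H](OC(=O)/C(C)=C/C)C/C(C)=C\[C@H](O)CC(=C)[C@@H]2OC(C)=O | target

Total step count: 21. Longest linear sequence: 20 steps (1/2 → 33 through steps 1–9 and 11–21; step 10 is a one-step side branch).

Steps most likely to fail

Step 16 (key step). The 1,3-elimination may close the episulfone with the two ring arms trans and so deliver the E ring alkene, and E1cB loss of the C2 silyloxide from the C1 carbanion may compete with bromination. The fallback sets out from 23 and comes back at 26. The contraction is run as before, and any (E)-cyclodecenol F1 is not discarded but equilibrated by reversible thiyl-radical addition (PhSSPh, hν, benzene) to the less strained Z isomer 26. Geometry is then set by thermodynamic radical isomerisation instead of by kinetic control in the episulfone closure.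

Step 13. Intermolecular S-alkylation (oligomers) may outrun closure of the eleven-membered ring, and SN2 at the β-oxygenated primary chloride is slow. The fallback sets out from 20 and comes back at 21. Potassium thioacetate in DMF displaces the chloride to give the S-acetyl thiol F2. Methanolysis (K2CO3, MeOH) and iodine oxidation at high dilution close the twelve-membered cyclic disulfide F3, a reliable macrocyclisation. Sulfur extrusion with (Et2N)3P in hot benzene (phosphine attack on sulfur, then thiolate SN2 at C1) contracts F3 to sulfide 21.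

Step 11. Facial selectivity at C7 may be poor, and the syn preference may erode through open transition states of the allylindium species in water. The fallback sets out from 14 and comes back at 19. Acetylation (Ac2O, DMAP) gives the Baylis–Hillman acetate F4. Copper-catalysed SN2′ borylation with B2pin2 gives the 2-(methoxycarbonyl)allylboronate F5, in which C6 is cis to CH2B. Its allylboration of 18 (toluene, warm, or Sc(OTf)3 catalysis) runs through a closed chair transition state (type I) and, after aqueous work-up, should give the syn adduct 19 with the same A1,3-controlled facial bias.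

Further compounds

F1 | step 16 | (E)-isomer of cyclodecenol 26 (C1=C10 E) | C/C1=C\[C@H](O[Si](C)(C)C(C)(C)C)CC(=C)[C@H](O[Si](CC)(CC)CC)[C@H](O[Si](CC)(CC)CC)[C@H](C(=C)CO[Si](CC)(CC)CC)[C@H](O)C1
F2 | step 13 | S-acetyl thiol: 20 with C1–SAc in place of C1–Cl | CC(=O)SC[C@H](O[Si](C)(C)C(C)(C)C)CC(=C)[C@H](O[Si](CC)(CC)CC)[C@H](O[Si](CC)(CC)CC)[C@H](C(=C)CO)[C@H](O)CC(C)S
F3 | step 13 | twelve-membered cyclic disulfide (S–S bridges C1 and C10) | C1[C@H](O[Si](C)(C)C(C)(C)C)CC(=C)[C@H](O[Si](CC)(CC)CC)[C@H](O[Si](CC)(CC)CC)[C@H](C(=C)CO)[C@H](O)CC(C)SS1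
F4 | step 11 | Baylis–Hillman acetate of 14 (C3 epimers) | ClC[C@H](O[Si](C)(C)C(C)(C)C)CC(=C)[C@H](O[Si](CC)(CC)CC)[C@H](O[Si](CC)(CC)CC)C(OC(C)=O)C(=C)C(=O)OC
F5 | step 11 | pinacol 2-(methoxycarbonyl)allylboronate (C6 cis to CH2B; 2E by CIP) | ClC[C@H](O[Si](C)(C)C(C)(C)C)CC(=C)[C@H](O[Si](CC)(CC)CC)[C@H](O[Si](CC)(CC)CC)/C=C(\CB1OC(C)(C)C(C)(C)O1)C(=O)OC
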